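**Retrosynthetic overview**
1. Target 16 ⇒ diterpenoic acid 13 + (R)-glycidyl acetate 15; carboxylate opening at the epoxide CH2 gives the 1-acyl-3-acetyl-sn-glycerol with free 2-OH in one step.
2. 13 ⇒ C5-methyl bicycle 8 + prenyl bromide 9; the 4-methylpent-3-enyl chain is the vinylic methyl plus a prenyl unit (allyl-anion alkylation).
3. Bicycle 7 ⇒ monocyclic ester 4: the ester α-carbon (future C1, made electrophilic) bonds to the tetrasubstituted ring olefin (future C8a); the ring-fusion cation (C4a) is quenched by 1,2-shift of a C5 methyl and loss of H6, as in the presumed biogenesis.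
4. 4 ⇒ dihydro-β-ionone 1 + triethyl phosphonoacetate 2 (olefination, then asymmetric conjugate reduction); the C2 methyl stereocentre then controls C1, C4a and C8a.
5. Ring order: ring B (the cyclohexene) is carried in from 1; ring A (the ring bearing the ester) is closed in the key step 3.

Assumption: the biogenesis is taken as cationic — a monocyclic geranylgeranoate with a tetrasubstituted ring olefin, closure of ring A across that olefin, methyl shift to the ring fusion, proton loss; here the prenyl end of the side chain is added after the cationic step.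

**Step 1**
Reactants: 1 dihydro-β-ionone; 2 triethyl phosphonoacetate
Product: 3 ethyl (2E)-3-methyl-5-(2,6,6-trimethylcyclohex-1-en-1-yl)pent-2-enoate
Conditions: NaH, THF, 0 → 60 °C; E isomer separated by chromatography
Reagents that add atoms: none
Why: Horner–Wadsworth–Emmons olefination of the methyl ketone, E-selective (about 4:1); no stereocentre is formed.

**Step 2**
Reactants: 3 ethyl (2E)-3-methyl-5-(2,6,6-trimethylcyclohex-1-en-1-yl)pent-2-enoate
Product: 4 ethyl (3R)-3-methyl-5-(2,6,6-trimethylcyclohex-1-en-1-yl)pentanoate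
Conditions: Cu(OAc)2 (3 mol %), (S)-p-Tol-BINAP, (EtO)2MeSiH, t-BuOH, toluene, rt
Reagents that add atoms: none
Why: Copper hydride asymmetric conjugate reduction (Buchwald type); hydride adds to one face of the E-enoate β-carbon to give the 3R ester (same sense as ethyl geranate → ethyl (R)-citronellate with this ligand, stated from memory and to be confirmed on the first run), and the isolated tetrasubstituted olefin is inert.

**Step 3 (key step)**
Reactants: 4 ethyl (3R)-3-methyl-5-(2,6,6-trimethylcyclohex-1-en-1-yl)pentanoate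
Product: 7 ethyl (1S,2R,4aR,8aR)-2,4a,5,8a-tetramethyl-1,2,3,4,4a,7,8,8a-octahydronaphthalene-1-carboxylate, via ketene silyl acetal 5 (not isolated), via α-iodanyl ester 6 (not isolated)
Conditions: LDA, TMSCl, THF, −78 °C; then PhI(OAc)2, BF3·OEt2, 2,6-di-tert-butyl-4-methylpyridine, CH2Cl2, −78 → −20 °C; then NaOEt, EtOH, rt
Reagents that add atoms: none
Why: Proposed new method: PhI(OAc)2/BF3 umpoles ketene silyl acetal 5 to the α-iodanyl ester 6 (enolonium chemistry, known to alkylate allylsilanes, which are about as nucleophilic as a tetraalkylethylene), the ring olefin displaces PhI at the α-carbon through a chair transition state (six-membered ring and tertiary cation, cf. the Johnson π-route and inversion-type Friedel–Crafts alkylation with lactate sulfonates), and the C4a cation is discharged as in the presumed biogenesis by antiperiplanar 1,2-shift of a C5 methyl and loss of H6 (Wagner–Meerwein shift, E1); the 3R methyl sits equatorial to avoid a 1,3-diaxial clash with the axial C8a methyl (sets C8a), the anti shift gives the cis ring-fusion methyls (sets C4a), and the epimerisable ester settles equatorial, trans to the C2 methyl, under NaOEt (sets C1).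

**Step 4**
Reactants: 7 ethyl (1S,2R,4aR,8aR)-2,4a,5,8a-tetramethyl-1,2,3,4,4a,7,8,8a-octahydronaphthalene-1-carboxylate
Product: 8 [(1S,2R,4aR,8aR)-2,4a,5,8a-tetramethyl-1,2,3,4,4a,7,8,8a-octahydronaphthalen-1-yl]methanol
Conditions: LiAlH4, THF, 0 °C → reflux
Reagents that add atoms: none
Why: Hydride reduction of the hindered ester to the primary alcohol; no stereocentre is touched and the olefin is inert.

**Step 5**
Reactants: 8 [(1S,2R,4aR,8aR)-2,4a,5,8a-tetramethyl-1,2,3,4,4a,7,8,8a-octahydronaphthalen-1-yl]methanol; 9 prenyl bromide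
Product: 11 [(1S,2R,4aR,8aR)-2,4a,8a-trimethyl-5-(4-methylpent-3-en-1-yl)-1,2,3,4,4a,7,8,8a-octahydronaphthalen-1-yl]methanol, via dipotassium alkoxide-allyl dianion 10 (not isolated)
Conditions: n-BuLi/KOt-Bu (2.2 equiv each), THF–hexane, −78 → −20 °C; then 9 (1.0 equiv), −78 °C
Reagents that add atoms: none
Why: Schlosser-base allylic metalation followed by SN2 alkylation: after O-deprotonation the C5 methyl is metalated (primary site, and the more stable allyl anion; cf. α-pinene at C10), and the allylpotassium attacks prenyl bromide through its unhindered CH2 end, which keeps the C5=C6 olefin; no stereocentre changes.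

**Step 6**
Reactants: 11 [(1S,2R,4aR,8aR)-2,4a,8a-trimethyl-5-(4-methylpent-3-en-1-yl)-1,2,3,4,4a,7,8,8a-octahydronaphthalen-1-yl]methanol
Product: 13 (1S,2R,4aR,8aR)-2,4a,8a-trimethyl-5-(4-methylpent-3-en-1-yl)-1,2,3,4,4a,7,8,8a-octahydronaphthalene-1-carboxylic acid, via aldehyde 12 (not isolated)
Conditions: TEMPO (10 mol %), PhI(OAc)2, CH2Cl2, rt; then NaClO2, NaH2PO4, 2-methyl-2-butene, t-BuOH/H2O, rt
Reagents that add atoms: sodium chlorite, [Na+].[O-]Cl=O
Why: TEMPO/PhI(OAc)2 oxidation to the aldehyde, then Pinnick oxidation with 2-methyl-2-butene scavenging HOCl so both trisubstituted olefins survive; C1 keeps its thermodynamically preferred equatorial configuration.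

**Step 7**
Reactants: 14 (S)-glycidol
Product: 15 (R)-glycidyl acetate
Conditions: Ac2O, pyridine, CH2Cl2, 0 °C
Reagents that add atoms: acetic anhydride, CC(=O)OC(C)=O
Why: O-acetylation; the stereocentre is untouched (the descriptor changes from S to R only through CIP priorities).

**Step 8**
Reactants: 13 (1S,2R,4aR,8aR)-2,4a,8a-trimethyl-5-(4-methylpent-3-en-1-yl)-1,2,3,4,4a,7,8,8a-octahydronaphthalene-1-carboxylic acid; 15 (R)-glycidyl acetate
Product: 16 (2S)-3-acetoxy-2-hydroxypropyl (1S,2R,4aR,8aR)-2,4a,8a-trimethyl-5-(4-methylpent-3-en-1-yl)-1,2,3,4,4a,7,8,8a-octahydronaphthalene-1-carboxylate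
Conditions: racemic Co(salen)(OAc) (salen = N,N'-bis(3,5-di-tert-butylsalicylidene)-trans-1,2-cyclohexanediamine dianion; trivalent cobalt, 5 mol %), i-Pr2NEt, t-BuOMe, rt
Reagents that add atoms: none
Why: Cobalt–salen catalysed ring opening of a terminal epoxide by a carboxylic acid (Jacobsen type) at the unsubstituted CH2; the glycerol stereocentre is not touched, so the (2S) 1-acyl-3-acetyl-sn-glycerol forms directly, and room temperature limits acyl migration.

**Compound list**
1 | dihydro-β-ionone, 4-(2,6,6-trimethylcyclohex-1-en-1-yl)butan-2-one | CC(=O)CCC1=C(C)CCCC1(C)C | starting material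
2 | triethyl phosphonoacetate | CCOC(=O)CP(=O)(OCC)OCC | starting material
3 | ethyl (2E)-3-methyl-5-(2,6,6-trimethylcyclohex-1-en-1-yl)pent-2-enoate | CCOC(=O)/C=C(\C)CCC1=C(C)CCCC1(C)C | intermediate
4 | ethyl (3R)-3-methyl-5-(2,6,6-trimethylcyclohex-1-en-1-yl)pentanoate | CCOC(=O)C[C@H](C)CCC1=C(C)CCCC1(C)C | intermediate
5 | (3R)-1-ethoxy-3-methyl-5-(2,6,6-trimethylcyclohex-1-en-1-yl)-1-(trimethylsilyloxy)pent-1-ene (ketene silyl acetal, E/Z mixture) | CCOC(O[Si](C)(C)C)=C[C@H](C)CCC1=C(C)CCCC1(C)C | intermediate (not isolated)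
6 | ethyl (3R)-2-[acetoxy(phenyl)-λ3-iodanyl]-3-methyl-5-(2,6,6-trimethylcyclohex-1-en-1-yl)pentanoate (C2 epimers) | CCOC(=O)C(I(OC(C)=O)c1ccccc1)[C@H](C)CCC1=C(C)CCCC1(C)C | intermediate (not isolated)
7 | ethyl (1S,2R,4aR,8aR)-2,4a,5,8a-tetramethyl-1,2,3,4,4a,7,8,8a-octahydronaphthalene-1-carboxylate | CCOC(=O)[C@H]1[C@H](C)CC[C@]2(C)C(C)=CCC[C@]12C | intermediate
8 | [(1S,2R,4aR,8aR)-2,4a,5,8a-tetramethyl-1,2,3,4,4a,7,8,8a-octahydronaphthalen-1-yl]methanol | OC[C@H]1[C@H](C)CC[C@]2(C)C(C)=CCC[C@]12C | intermediate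
9 | prenyl bromide, 1-bromo-3-methylbut-2-ene | CC(C)=CCBr | starting material
10 | dipotassium salt of 8 deprotonated at OH and at the C5 methyl (alkoxide-allyl dianion) | [K+].[K+].[O-]C[C@H]1[C@H](C)CC[C@]2(C)C([CH2-])=CCC[C@]12C | intermediate (not isolated)
11 | [(1S,2R,4aR,8aR)-2,4a,8a-trimethyl-5-(4-methylpent-3-en-1-yl)-1,2,3,4,4a,7,8,8a-octahydronaphthalen-1-yl]methanol | OC[C@H]1[C@H](C)CC[C@]2(C)C(CCC=C(C)C)=CCC[C@]12C | intermediate
12 | (1S,2R,4aR,8aR)-2,4a,8a-trimethyl-5-(4-methylpent-3-en-1-yl)-1,2,3,4,4a,7,8,8a-octahydronaphthalene-1-carbaldehyde | O=C[C@H]1[C@H](C)CC[C@]2(C)C(CCC=C(C)C)=CCC[C@]12C | intermediate (not isolated)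
13 | (1S,2R,4aR,8aR)-2,4a,8a-trimethyl-5-(4-methylpent-3-en-1-yl)-1,2,3,4,4a,7,8,8a-octahydronaphthalene-1-carboxylic acid | OC(=O)[C@H]1[C@H](C)CC[C@]2(C)C(CCC=C(C)C)=CCC[C@]12C | intermediate
14 | (S)-glycidol, (2S)-oxiran-2-ylmethanol | OC[C@H]1CO1 | starting material
15 | (R)-glycidyl acetate, (2R)-oxiran-2-ylmethyl acetate | CC(=O)OC[C@H]1CO1 | intermediate
16 | (2S)-3-acetoxy-2-hydroxypropyl (1S,2R,4aR,8aR)-2,4a,8a-trimethyl-5-(4-methylpent-3-en-1-yl)-1,2,3,4,4a,7,8,8a-octahydronaphthalene-1-carboxylate | CC(=O)OC[C@H](O)COC(=O)[C@H]1[C@H](C)CC[C@]2(C)C(CCC=C(C)C)=CCC[C@]12C | target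

**Totals**
Total step count: 8. Longest linear sequence: 7 (steps 1–6 and 8).

**Three steps most likely to fail**

Step 3. The α-iodanyl ester 6 may be diverted (α-acetoxylation, loss of the β-hydrogen to the enoate, spiro five-ring closure). The fallback replaces the electrophile but not the cation that follows, so it does not cover proton loss at C4a before the methyl shift. Fallback from 4 back to 7 through a sulfur-stabilised cation: LDA then PhSSPh gives ethyl (3R)-3-methyl-2-(phenylsulfanyl)-5-(2,6,6-trimethylcyclohex-1-en-1-yl)pentanoate F1. NCS in CCl4 gives the α-chloro sulfide ethyl (3R)-2-chloro-3-methyl-2-(phenylsulfanyl)-5-(2,6,6-trimethylcyclohex-1-en-1-yl)pentanoate F2. SnCl4 in CH2Cl2 at −78 °C ionises F2 to the acylthionium ion (Pummerer-type cation–olefin cyclisation), which closes ring A with the same methyl shift and proton loss to give ethyl (2R,4aR,8aS)-2,4a,5,8a-tetramethyl-1-(phenylsulfanyl)-1,2,3,4,4a,7,8,8a-octahydronaphthalene-1-carboxylate F3. Reductive desulfurisation with lithium 4,4'-di-tert-butylbiphenylide (THF, −78 °C), protonation and NaOEt equilibration return 7.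

Step 5. Metalation may occur in part at the ring C7 methylene, the allyl anion may react at its ring end, or the alkoxide may be O-prenylated. Fallback from 7 to 11 by allylic oxidation and sulfone coupling: SeO2 (cat.)/t-BuOOH oxidises only the C5 methyl (the neighbouring C4a has no hydrogen) to ethyl (1S,2R,4aS,8aR)-5-(hydroxymethyl)-2,4a,8a-trimethyl-1,2,3,4,4a,7,8,8a-octahydronaphthalene-1-carboxylate F4. PBr3 gives ethyl (1S,2R,4aS,8aR)-5-(bromomethyl)-2,4a,8a-trimethyl-1,2,3,4,4a,7,8,8a-octahydronaphthalene-1-carboxylate F5. Lithiated prenyl phenyl sulfone displaces the bromide through its α-carbon to give ethyl (1S,2R,4aR,8aR)-2,4a,8a-trimethyl-5-[4-methyl-2-(phenylsulfonyl)pent-3-en-1-yl]-1,2,3,4,4a,7,8,8a-octahydronaphthalene-1-carboxylate F6. Pd(dppp)Cl2 with excess LiBHEt3 removes the sulfonyl group and reduces the ester, returning 11.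

Step 8. The hindered acid may open the epoxide slowly or unselectively, and the acetyl group may migrate to the 2-OH. Fallback from 13 to 16 with the glycerol oxygens differentiated by protection: the caesium salt of 13 (Cs2CO3, DMF) is alkylated with the tosylate of (R)-solketal to give [(4S)-2,2-dimethyl-1,3-dioxolan-4-yl]methyl (1S,2R,4aR,8aR)-2,4a,8a-trimethyl-5-(4-methylpent-3-en-1-yl)-1,2,3,4,4a,7,8,8a-octahydronaphthalene-1-carboxylate F7. 80 % aqueous AcOH at rt removes the acetonide to give (2S)-2,3-dihydroxypropyl (1S,2R,4aR,8aR)-2,4a,8a-trimethyl-5-(4-methylpent-3-en-1-yl)-1,2,3,4,4a,7,8,8a-octahydronaphthalene-1-carboxylate F8. Vinyl acetate with Candida antarctica lipase B acetylates only the primary hydroxyl, giving 16.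

**Further compounds**
F1 | step 3 | ethyl (3R)-3-methyl-2-(phenylsulfanyl)-5-(2,6,6-trimethylcyclohex-1-en-1-yl)pentanoate | CCOC(=O)C(Sc1ccccc1)[C@H](C)CCC1=C(C)CCCC1(C)C
F2 | step 3 | ethyl (3R)-2-chloro-3-methyl-2-(phenylsulfanyl)-5-(2,6,6-trimethylcyclohex-1-en-1-yl)pentanoate | CCOC(=O)C(Cl)(Sc1ccccc1)[C@H](C)CCC1=C(C)CCCC1(C)C
F3 | step 3 | ethyl (2R,4aR,8aS)-2,4a,5,8a-tetramethyl-1-(phenylsulfanyl)-1,2,3,4,4a,7,8,8a-octahydronaphthalene-1-carboxylate | CCOC(=O)C1(Sc2ccccc2)[C@H](C)CC[C@]3(C)C(C)=CCC[C@]13C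
F4 | step 5 | ethyl (1S,2R,4aS,8aR)-5-(hydroxymethyl)-2,4a,8a-trimethyl-1,2,3,4,4a,7,8,8a-octahydronaphthalene-1-carboxylate | CCOC(=O)[C@H]1[C@H](C)CC[C@]2(C)C(CO)=CCC[C@]12C
F5 | step 5 | ethyl (1S,2R,4aS,8aR)-5-(bromomethyl)-2,4a,8a-trimethyl-1,2,3,4,4a,7,8,8a-octahydronaphthalene-1-carboxylate | CCOC(=O)[C@H]1[C@H](C)CC[C@]2(C)C(CBr)=CCC[C@]12C
F6 | step 5 | ethyl (1S,2R,4aR,8aR)-2,4a,8a-trimethyl-5-[4-methyl-2-(phenylsulfonyl)pent-3-en-1-yl]-1,2,3,4,4a,7,8,8a-octahydronaphthalene-1-carboxylate | CCOC(=O)[C@H]1[C@H](C)CC[C@]2(C)C(CC(C=C(C)C)S(=O)(=O)c3ccccc3)=CCC[C@]12C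
F7 | step 8 | [(4S)-2,2-dimethyl-1,3-dioxolan-4-yl]methyl (1S,2R,4aR,8aR)-2,4a,8a-trimethyl-5-(4-methylpent-3-en-1-yl)-1,2,3,4,4a,7,8,8a-octahydronaphthalene-1-carboxylate | CC1(C)OC[C@@H](COC(=O)[C@H]2[C@H](C)CC[C@]3(C)C(CCC=C(C)C)=CCC[C@]23C)O1
F8 | step 8 | (2S)-2,3-dihydroxypropyl (1S,2R,4aR,8aR)-2,4a,8a-trimethyl-5-(4-methylpent-3-en-1-yl)-1,2,3,4,4a,7,8,8a-octahydronaphthalene-1-carboxylate | OC[C@H](O)COC(=O)[C@H]1[C@H](C)CC[C@]2(C)C(CCC=C(C)C)=CCC[C@]12C
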